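In a one-step world every bit of substrate lost would stand as target, and the loss would answer the question. These flasks are tested against that picture below.

all flasks: gas phase 200 mM (held)

| charge | substrate | free catalyst | remark | time |
|---|---|---|---|---|
| alder | 3 M | 6 mM | the very flask that is asked about, followed so far |  |
| ash | 3 M | 12 mM | run made earlier |  |
| flask | 3.0 M | 6.0 mM |  | 1.0 h |

| run | time / min | target / % | substrate / % |
|---|---|---|---|
| alder | 0.417 | 0 | 99.0 |
| alder | 0.667 | 1.8 | 99.5 |
| alder | 1.00 | 1.0 | 99.0 |
| alder | 2.00 | 2.1 | 95.8 |
| alder | 3.00 | 4.7 | 93.4 |
| alder | 5.00 | 7.0 | 88.2 |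
| ash | 2.00 | 5.6 | 94.7 |
| ash | 3.00 | 7.1 | 90.1 |
| ash | 5.00 | 7.5 | 86.4 |
| ash | 8.00 | 9.4 | 78.1 |
| ash | 15.0 | 15.4 | 65.3 |
| ash | 25.0 | 20.1 | 56.8 |

(each reading ± 1 percentage point)

- at the start none of the gas is dissolved
- the numbers in the tables scatter by 1 percentage point (one standard deviation)
- on the list of suspects stand: gas phase <-> dissolved gas; substrate + dissolved gas + free catalyst -> free catalyst + target; 2 free catalyst -> spent catalyst; target <-> isomer of the product

* how much target there is at 1.0 h, in percent of the substrate charged
* the change that raises the amount of target at 1.0 h, in percent of the substrate charged most ("none" if none brings more than 2 percentage points) (epsilon / theta / delta / none)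
* amount of target at 1.0 h, in percent of the substrate charged, after delta

- epsilon: doubling the saturation concentration of gas phase, all else as stated
- theta: doubling the transfer coefficient of the gas phase, all else as stated
- delta: doubling the amount of free catalyst, all else as stated

1. Over the last two readings of ash, 45.6% of the lost substrate stands as target. This target share, target present per substrate lost, turns a loss into a yield.

2. Count the loss as L = ln(c(substrate charged)/c(substrate)). Ash gives 0.426 at 15.0 min and 0.566 at 25.0 min. If two free catalyst do combine to spent catalyst, free catalyst falls late on as one over time, so L climbs a fixed step per factor of time: 0.273 per unit of ln(time).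

3. That death makes charge times time the clock. Alder, with half the catalyst of ash, stands at 1.0 h where ash stands at 30.0 min, so L reaches 0.615.

4. The weak link is this clock, which leaves the gas uncounted, though none of the gas is dissolved at the start. The clock puts alder at 5.00 min behind ash at 3.00 min, yet alder reads 0.126 against 0.104. Adding that offset gives 0.637.

5. The loss is then 47.1%, and the share makes it 21.5% of target.

6. Delta makes the flask ash continued to 1.0 h: 25.2%, a gain of 3.7 percentage points. Epsilon doubles L: 32.8%, a gain of 11 points. Theta, doubling the transfer coefficient, speeds the filling of dissolved gas; the one mark of that filling reckoned here is the offset, small beside L, so epsilon is the choice here.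

The forecast, above this reckoning on y, says 26% (22% to 31%), 27.5% (24% to 33%) after delta, and epsilon: “Doubling saturation doubles the rate at every stage”.

The flask gives 21.4%, 23.5% after delta, and epsilon, worth 10 points.

    gas phase ⇌ dissolved gas, rate k1*(csat - [dissolved gas]) (kL = 0.0170 s⁻¹)
    substrate + dissolved gas + free catalyst → free catalyst + target (k = 0.960 M⁻² s⁻¹)
    2 free catalyst → spent catalyst (k = 0.210 M⁻¹ s⁻¹)
    target ⇌ isomer of the product (K = 1.60, k = 0.00700 s⁻¹)

At 1.0 h the flask has lost 55.0% of its substrate, not the 47.1% reckoned, and the target share makes 25.1% of that loss against 21.4% present. The neighbour flask, the same charge read at 4.0 h, keeps 25% of its substrate. The share turns that loss into 34.2%, and the neighbour holds 28.9% of target beside 46.1% of isomer of the product.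

(The runs were computed for an exercise.)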